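**Retrosynthetic overview**

1. The target ring is O1–C2(H, C23 chain, the only stereocentre)–C3H2–C4(=O)–C5H=C6(CH3). The plan rests on C6: it carries CH3 and O1 and lies 1,3 to C2 across O1, so at the saturated level C6/C5/C4 are C3/C2/C1 of (S)-3-hydroxybutanoate, and C6 can steer C2 before being flattened.
2. C5=C6 is made last, by sulfoxide syn-elimination from the 2,6-cis-5-(phenylsulfanyl)tetrahydropyran-4-one 12.
3. C2–C3 of 12 comes from a Me2AlCl-promoted O-to-C 1,3-shift (Petasis–Ferrier) of the 4-methylidene-1,3-dioxane 11. The dioxane (closed in step 6) is only a tether; the pyranone ring closes in step 8.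
4. 11 comes from Cp2TiMe2 methylenation of cis-dioxanone 10, itself from Me3SiOTf acetalisation of silylated hydroxy acid 9 with aldehyde 3.
5. 9 comes from methyl (S)-3-hydroxybutanoate 4 and PhSSPh 5 (dianion sulfenylation); 3 comes from nervonic acid 1.

Key step: step 8

Assumption: the sulfur-bearing centre C5 is drawn as the anti (5,6-trans) isomer expected from the chelated dianion; it is destroyed in step 10, so its configuration never reaches the target. Pyranone ring positions are numbered as in the target throughout.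

**Route**

Step 1
Reactants: 1 nervonic acid, (15Z)-tetracos-15-enoic acid
Product: 2 (15Z)-tetracos-15-en-1-ol
Conditions: LiAlH4, THF, 0 °C → rt; H2O/aq. NaOH work-up
Reagents that add atoms: none
Why: Hydride reduction of a carboxylic acid to the primary alcohol; the isolated Z-alkene is inert to LiAlH4.

Step 2
Reactants: 2 (15Z)-tetracos-15-en-1-ol
Product: 3 (15Z)-tetracos-15-enal
Conditions: Dess–Martin periodinane, CH2Cl2, 0 °C → rt
Reagents that add atoms: none
Why: Dess–Martin oxidation stops cleanly at the aldehyde and does not touch or isomerise the Z-alkene; the aldehyde is used fresh.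

Step 3
Reactants: 4 methyl (S)-3-hydroxybutanoate; 5 diphenyl disulfide
Product: 7 methyl (2S,3S)-3-hydroxy-2-(phenylsulfanyl)butanoate, via chelated dilithium alkoxide-enolate 6 (not isolated)
Conditions: LiN(iPr)2 (2.2 equiv), THF, −78 → −20 °C; inverse addition to PhSSPh (1.1 equiv), THF, −78 °C; aq. NH4Cl
Reagents that add atoms: diphenyl disulfide (compound 5), c1ccc(cc1)SSc1ccccc1
Why: Fráter–Seebach dianion chemistry combined with enolate sulfenylation by a disulfide; the electrophile should approach the lithium-chelated enolate on the face away from the C3 methyl, setting C2 anti to the hydroxyl (2S), and inverse addition limits proton transfer to unreacted dianion.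

Step 4
Reactants: 7 methyl (2S,3S)-3-hydroxy-2-(phenylsulfanyl)butanoate
Product: 8 (2S,3S)-3-hydroxy-2-(phenylsulfanyl)butanoic acid
Conditions: LiOH·H2O, THF/H2O, 0 °C; then 1 M HCl to pH 2–3
Reagents that add atoms: lithium hydroxide, [Li+].[OH-]
Why: Ester saponification by acyl–oxygen cleavage; at 0 °C hydrolysis of the activated α-sulfanyl ester should outrun retro-aldol and α-epimerisation, and the carboxylate once formed is configurationally safe.

Step 5
Reactants: 8 (2S,3S)-3-hydroxy-2-(phenylsulfanyl)butanoic acid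
Product: 9 trimethylsilyl (2S,3S)-2-(phenylsulfanyl)-3-[(trimethylsilyl)oxy]butanoate
Conditions: (Me3Si)2NH, CH2Cl2, rt; evaporate, use crude
Reagents that add atoms: hexamethyldisilazane, C[Si](C)(C)N[Si](C)(C)C
Why: Neutral bis-silylation of acid and alcohol driven by loss of ammonia; no base or acid strong enough to disturb C2 or C3 is present.

Step 6
Reactants: 9 trimethylsilyl (2S,3S)-2-(phenylsulfanyl)-3-[(trimethylsilyl)oxy]butanoate; 3 (15Z)-tetracos-15-enal
Product: 10 (2S,5S,6S)-6-methyl-5-(phenylsulfanyl)-2-[(14Z)-tricos-14-en-1-yl]-1,3-dioxan-4-one (2,6-cis, 5,6-trans)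
Conditions: Me3SiOTf (10–20 mol %), CH2Cl2, −78 °C; pyridine quench
Reagents that add atoms: none
Why: Silyl-triflate-catalysed acetalisation of a bis-silylated β-hydroxy acid with an aldehyde (Noyori-type, as used for Petasis–Ferrier unions); ring closure through the oxocarbenium ion places the C23 chain equatorial, cis to the equatorial C6 methyl, so the acetal carbon C2 is set by C6.

Step 7
Reactants: 10 (2S,5S,6S)-6-methyl-5-(phenylsulfanyl)-2-[(14Z)-tricos-14-en-1-yl]-1,3-dioxan-4-one
Product: 11 (2S,5S,6S)-6-methyl-4-methylidene-5-(phenylsulfanyl)-2-[(14Z)-tricos-14-en-1-yl]-1,3-dioxane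
Conditions: Cp2TiMe2 (2.5 equiv), THF, 65 °C, dark; hexanes, filtration through Et3N-treated basic alumina
Reagents that add atoms: dimethyltitanocene Cp2TiMe2, C[Ti+2]C.c1cc[cH-]c1.c1cc[cH-]c1
Why: Petasis methylenation: thermally generated Cp2Ti=CH2 converts the lactone carbonyl into the exocyclic enol ether through an oxatitanacyclobutane, under non-acidic, weakly basic conditions that should spare the acetal, the α-sulfanyl centre and the unstrained internal Z-alkene.

Step 8
Reactants: 11 (2S,5S,6S)-6-methyl-4-methylidene-5-(phenylsulfanyl)-2-[(14Z)-tricos-14-en-1-yl]-1,3-dioxane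
Product: 12 (2R,5S,6S)-6-methyl-5-(phenylsulfanyl)-2-[(14Z)-tricos-14-en-1-yl]tetrahydro-4H-pyran-4-one (2,6-cis, 5,6-trans)
Conditions: Me2AlCl (1.5–2 equiv, hexanes), CH2Cl2, −78 °C → −20 °C; aq. NaHCO3
Reagents that add atoms: none
Why: Me2AlCl binds the enol-ether oxygen O3 and ionises the C2–O3 acetal bond, giving an (E)-oxocarbenium ion (O1=C2) tethered through C6–C5 to a dimethylaluminium enolate whose terminal CH2 then adds to C2, an O-to-C 1,3-shift that forms C2–C3. This is the Petasis–Ferrier rearrangement of 4-methylidene-1,3-dioxanes to tetrahydropyran-4-ones, which is itself the closest known reaction type. The one ring closes in a 6-(enolendo)-endo-trig mode through a chair in which the C6 methyl, the C5 phenylsulfanyl group and the C23 chain on the oxocarbenium carbon are all equatorial. The new stereocentre C2 is therefore set by C6 across O1 as 2,6-cis, which makes C2 (R) starting from the (S)-hydroxybutanoate carbon. The selectivity needed is 2,6-cis over 2,6-trans; it is secured by the equatorial preference of both flanking groups in the chair and by the cis ketone being the more stable isomer, while C5, C6 and the remote Z-alkene are not involved. The sulfide at C5 is a spectator in the bond reorganisation, and more than one equivalent of Me2AlCl at low temperature is used so that reversible S-coordination does not deprive O3 of Lewis acid.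

Step 9
Reactants: 12 (2R,5S,6S)-6-methyl-5-(phenylsulfanyl)-2-[(14Z)-tricos-14-en-1-yl]tetrahydro-4H-pyran-4-one
Product: 13 (2R,5S,6S)-6-methyl-5-(phenylsulfinyl)-2-[(14Z)-tricos-14-en-1-yl]tetrahydro-4H-pyran-4-one (mixture of epimers at sulfur)
Conditions: mCPBA (1.0 equiv), CH2Cl2, −78 °C; cold aq. Na2S2O3/NaHCO3 work-up
Reagents that add atoms: 3-chloroperoxybenzoic acid, OOC(=O)c1cccc(Cl)c1
Why: Peracid S-oxidation of a sulfide is far faster at −78 °C than epoxidation of an isolated Z-alkene or Baeyer–Villiger oxidation, so one equivalent should stop at the sulfoxide in a solvent that dissolves the lipid chain; the sulfur configuration is irrelevant.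

Step 10
Reactants: 13 (2R,5S,6S)-6-methyl-5-(phenylsulfinyl)-2-[(14Z)-tricos-14-en-1-yl]tetrahydro-4H-pyran-4-one
Product: 14 (2R)-6-methyl-2-[(14Z)-tricos-14-en-1-yl]-2,3-dihydro-4H-pyran-4-one (target)
Conditions: toluene, 70 °C
Reagents that add atoms: none
Why: Thermal sulfoxide syn-elimination (dehydrosulfenylation of an α-sulfinyl ketone): the sulfinyl group on C5 is cis to H6, which is the only β-hydrogen because C4 is the carbonyl, so C5=C6 forms regiospecifically as the vinylogous ester, erasing C6 and leaving C2 untouched under neutral conditions.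

**Compound list**

1 | nervonic acid, (15Z)-tetracos-15-enoic acid | CCCCCCCC/C=C\CCCCCCCCCCCCCC(=O)O | starting material
2 | (15Z)-tetracos-15-en-1-ol | CCCCCCCC/C=C\CCCCCCCCCCCCCCO | intermediate
3 | (15Z)-tetracos-15-enal | CCCCCCCC/C=C\CCCCCCCCCCCCCC=O | intermediate
4 | methyl (S)-3-hydroxybutanoate | C[C@H](O)CC(=O)OC | starting material
5 | diphenyl disulfide | c1ccc(cc1)SSc1ccccc1 | starting material
6 | chelated dilithium alkoxide-enolate of 4 | [Li+].[Li+].C[C@H]([O-])/C=C(\[O-])OC | intermediate
7 | methyl (2S,3S)-3-hydroxy-2-(phenylsulfanyl)butanoate | COC(=O)[C@@H](Sc1ccccc1)[C@H](C)O | intermediate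
8 | (2S,3S)-3-hydroxy-2-(phenylsulfanyl)butanoic acid | OC(=O)[C@@H](Sc1ccccc1)[C@H](C)O | intermediate
9 | trimethylsilyl (2S,3S)-2-(phenylsulfanyl)-3-[(trimethylsilyl)oxy]butanoate | C[Si](C)(C)OC(=O)[C@@H](Sc1ccccc1)[C@H](C)O[Si](C)(C)C | intermediate
10 | (2S,5S,6S)-6-methyl-5-(phenylsulfanyl)-2-[(14Z)-tricos-14-en-1-yl]-1,3-dioxan-4-one | CCCCCCCC/C=C\CCCCCCCCCCCCC[C@@H]1OC(=O)[C@@H](Sc2ccccc2)[C@H](C)O1 | intermediate
11 | (2S,5S,6S)-6-methyl-4-methylidene-5-(phenylsulfanyl)-2-[(14Z)-tricos-14-en-1-yl]-1,3-dioxane | CCCCCCCC/C=C\CCCCCCCCCCCCC[C@@H]1OC(=C)[C@@H](Sc2ccccc2)[C@H](C)O1 | intermediate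
12 | (2R,5S,6S)-6-methyl-5-(phenylsulfanyl)-2-[(14Z)-tricos-14-en-1-yl]tetrahydro-4H-pyran-4-one | CCCCCCCC/C=C\CCCCCCCCCCCCC[C@@H]1CC(=O)[C@@H](Sc2ccccc2)[C@H](C)O1 | intermediate
13 | (2R,5S,6S)-6-methyl-5-(phenylsulfinyl)-2-[(14Z)-tricos-14-en-1-yl]tetrahydro-4H-pyran-4-one, epimers at sulfur | CCCCCCCC/C=C\CCCCCCCCCCCCC[C@@H]1CC(=O)[C@@H](S(=O)c2ccccc2)[C@H](C)O1 | intermediate
14 | (2R)-6-methyl-2-[(14Z)-tricos-14-en-1-yl]-2,3-dihydro-4H-pyran-4-one | CCCCCCCC/C=C\CCCCCCCCCCCCC[C@@H]1CC(=O)C=C(C)O1 | target

**Step count**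

Total steps: 10. Longest linear sequence: 8 (steps 3–10, from 4).

**Steps most likely to fail**

Step 8 (Petasis–Ferrier rearrangement). The sulfide may compete with O3 for the aluminium or add reversibly to the oxocarbenium carbon as a five-membered sulfonium ion, slowing or diverting the C–C closure. The exocyclic enol ether may also migrate into the ring (C4=C5) under Lewis acid before ionisation, and 2,6-cis control may erode if the closure leaves the chair.

Fallback, setting out from 3 and coming back at 14: the pyranone is assembled by a catalytic asymmetric hetero-Diels–Alder (Mukaiyama aldol–cyclisation) reaction instead. Commercial (3E)-4-methoxypent-3-en-2-one F1 is silylated (Me3SiOTf, Et3N, Et2O, 0 °C) to (3E)-4-methoxy-2-[(trimethylsilyl)oxy]penta-1,3-diene F2. F2 is added to aldehyde 3 under a BINOL/Ti(OiPr)4 catalyst (4 Å sieves, Et2O, −20 °C), using the BINOL antipode that gives the (R)-carbinol, fixed in a trial run. The aldol-type adduct (2E,6R,20Z)-6-hydroxy-2-methoxynonacosa-2,20-dien-4-one F3 is closed with CF3CO2H in CH2Cl2, with loss of methanol, to give 14 directly.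

Step 7 (methylenation). The allylic phenylsulfanyl group of the product may undergo thermal 1,3-migration to the exocyclic carbon, the new double bond may move into conjugation with sulfur, the titanium methylidene may be held up by sulfur coordination, and the enol acetal may hydrolyse on isolation.

Fallback, setting out from 4 and 3 and coming back at 14: the sulfide is left out and regiocontrol is supplied by a reagent after the ring is made.
- Ester 4 is saponified (LiOH, THF/H2O) to (S)-3-hydroxybutanoic acid F4 and silylated ((Me3Si)2NH) to trimethylsilyl (S)-3-[(trimethylsilyl)oxy]butanoate F5.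
- F5 is condensed with 3 (Me3SiOTf, CH2Cl2, −78 °C) to (2S,6S)-6-methyl-2-[(14Z)-tricos-14-en-1-yl]-1,3-dioxan-4-one F6, which is methylenated (Cp2TiMe2, THF, 65 °C) to (2S,6S)-6-methyl-4-methylidene-2-[(14Z)-tricos-14-en-1-yl]-1,3-dioxane F7.
- F7 is rearranged (Me2AlCl, CH2Cl2, −78 °C) to cis-(2S,6R)-2-methyl-6-[(14Z)-tricos-14-en-1-yl]oxan-4-one F8. These operations are the established sulfur-free form of the sequence.
- The two α-methylenes of F8 differ only through methyl versus the C23 chain and are nearly enantiotopic. A chiral lithium amide (LiN[CH(CH3)Ph]2 as the (R,R) or (S,S) antipode, whichever removes the axial hydrogen on the methyl side, with LiCl and Me3SiCl in THF at −78 °C) should give trimethyl({(2S,6R)-2-methyl-6-[(14Z)-tricos-14-en-1-yl]-5,6-dihydro-2H-pyran-4-yl}oxy)silane F9.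
- Saegusa–Ito oxidation of F9 (Pd(OAc)2, MeCN, rt) gives 14. Any regioisomeric enone from imperfect reagent control would have to be separated.

Step 3 (dianion sulfenylation). Proton transfer from the more acidic product to unreacted dianion may cause double sulfenylation and incomplete conversion, facial selectivity on the chelate may be poor for a sulfur electrophile, and the dianion may undergo retro-aldol cleavage on warming.

Fallback, setting out from 5 and coming back at 8: sulfur is used as the nucleophile on a chiral-pool electrophile.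
- Commercial D-threonine F10 is diazotised in the presence of bromide (NaNO2, KBr, aq. H2SO4, 0 °C). This proceeds with overall retention through the α-lactone and gives (2R,3S)-2-bromo-3-hydroxybutanoic acid F11.
- Disulfide 5 is cleaved with NaBH4 in EtOH to sodium benzenethiolate F12.
- F12 displaces bromide from the sodium salt of F11 with inversion (aq. NaHCO3/EtOH, 0 °C → rt; this pH ionises the thiol but not the alcohol, which suppresses epoxide formation). Acidification gives 8.

**Further compounds**

F1 | step 8 | (3E)-4-methoxypent-3-en-2-one | CC(=O)/C=C(\C)OC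
F2 | step 8 | (3E)-4-methoxy-2-[(trimethylsilyl)oxy]penta-1,3-diene | C=C(O[Si](C)(C)C)/C=C(\C)OC
F3 | step 8 | (2E,6R,20Z)-6-hydroxy-2-methoxynonacosa-2,20-dien-4-one | CCCCCCCC/C=C\CCCCCCCCCCCCC[C@@H](O)CC(=O)/C=C(\C)OC
F4 | step 7 | (S)-3-hydroxybutanoic acid | C[C@H](O)CC(=O)O
F5 | step 7 | trimethylsilyl (S)-3-[(trimethylsilyl)oxy]butanoate | C[C@H](O[Si](C)(C)C)CC(=O)O[Si](C)(C)C
F6 | step 7 | (2S,6S)-6-methyl-2-[(14Z)-tricos-14-en-1-yl]-1,3-dioxan-4-one | CCCCCCCC/C=C\CCCCCCCCCCCCC[C@@H]1OC(=O)C[C@H](C)O1
F7 | step 7 | (2S,6S)-6-methyl-4-methylidene-2-[(14Z)-tricos-14-en-1-yl]-1,3-dioxane | CCCCCCCC/C=C\CCCCCCCCCCCCC[C@@H]1OC(=C)C[C@H](C)O1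
F8 | step 7 | (2S,6R)-2-methyl-6-[(14Z)-tricos-14-en-1-yl]oxan-4-one | CCCCCCCC/C=C\CCCCCCCCCCCCC[C@@H]1CC(=O)C[C@H](C)O1
F9 | step 7 | trimethyl({(2S,6R)-2-methyl-6-[(14Z)-tricos-14-en-1-yl]-5,6-dihydro-2H-pyran-4-yl}oxy)silane | CCCCCCCC/C=C\CCCCCCCCCCCCC[C@@H]1CC(O[Si](C)(C)C)=C[C@H](C)O1
F10 | step 3 | D-threonine | C[C@@H]([C@H](C(=O)O)N)O
F11 | step 3 | (2R,3S)-2-bromo-3-hydroxybutanoic acid | C[C@@H]([C@H](C(=O)O)Br)O
F12 | step 3 | sodium benzenethiolate | [Na+].[S-]c1ccccc1
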